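## Retrosynthetic overview
1. The target comes from a doubly benzyl-protected depside by global hydrogenolysis. The depside is cut at the aryl ester C(=O)–O bond into a ring A acid (2-OBn, 4-OMe) and a ring B phenol (benzyl ester, 2-OMe, free 4-OH).
2. Both halves come from one resorcylate, methyl olivetolate, by ordered O-alkylation. The free 4-OH reacts first and the hydrogen-bonded 2-OH second, followed by ester exchange.
3. Methyl olivetolate comes from a 6-pentylcyclohexane-1,3-dione-type ester by bromination and dehydrobromination.
4. Key C–C bond: intermolecular Michael addition of dimethyl malonate to (E)-non-3-en-2-one, followed in the same flask by Claisen ring closure.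
5. Ring order: the carbocycle is built once (step 1), aromatised (step 2) and then divided into the ring A and ring B series. No other ring is formed.

Assumption: the target has no stereocentre and no stereogenic axis, so it is achiral. The stereocentres of the early non-aromatic intermediates are racemic and are erased on aromatisation.

## Route

Step 1
Reactants: 1 (E)-non-3-en-2-one; 2 dimethyl malonate
Product: 4 methyl 2-hydroxy-4-oxo-6-pentylcyclohex-2-ene-1-carboxylate (racemic trans/cis mixture), via Michael adduct 3 (not isolated)
Conditions: NaOMe (1.2 equiv), 2 (1.2 equiv), MeOH, reflux, 3 h; then aq HCl to pH 3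
Reagents that add atoms: none
Why: Sodium dimethyl malonate adds 1,4 to the enone (intermolecular Michael addition), and the methyl-ketone enolate of 3 then closes the six-membered ring on one ester (Dieckmann-type Claisen condensation), driven by the stabilised 1,3-dione enolate; the two new stereocentres form racemic and are erased in step 2.

Step 2
Reactants: 4 methyl 2-hydroxy-4-oxo-6-pentylcyclohex-2-ene-1-carboxylate
Product: 6 methyl 2,4-dihydroxy-6-pentylbenzoate (methyl olivetolate), via bromo enol 5 (not isolated)
Conditions: Br2 (1.0 equiv), DMF, 0 °C, 1 h; then 80 °C, 12 h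
Reagents that add atoms: bromine, BrBr (its atom is held only in intermediate 5)
Why: Electrophilic C-bromination of the enolised 1,3-dione, thermal loss of HBr and tautomerisation (bromination–dehydrobromination aromatisation) give the resorcylate and remove both stereocentres, while 80 °C is too low for loss of the ester group.

Compound 6 is divided: about 45 % goes to steps 3–5 (ring A) and about 55 % to steps 6–10 (ring B).

Step 3
Reactants: 6 methyl 2,4-dihydroxy-6-pentylbenzoate
Product: 7 methyl 2-hydroxy-4-methoxy-6-pentylbenzoate
Conditions: MeI (1.05 equiv), K2CO3 (1.1 equiv), acetone, reflux, 6 h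
Reagents that add atoms: iodomethane, CI
Why: Williamson ether synthesis alkylates only the free, more acidic 4-OH, because the 2-OH is locked in a hydrogen bond to the ester carbonyl; no stereocentre is formed.

Step 4
Reactants: 7 methyl 2-hydroxy-4-methoxy-6-pentylbenzoate
Product: 8 methyl 2-(benzyloxy)-4-methoxy-6-pentylbenzoate
Conditions: BnBr (1.3 equiv), K2CO3 (2 equiv), DMF, 60 °C, 12 h
Reagents that add atoms: benzyl bromide, BrCc1ccccc1
Why: Williamson benzylation in a polar aprotic solvent with excess base and heat overcomes the chelated hydrogen bond and caps the last phenol, so it cannot slow the hydrolysis or compete in the coupling.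

Step 5
Reactants: 8 methyl 2-(benzyloxy)-4-methoxy-6-pentylbenzoate
Product: 9 2-(benzyloxy)-4-methoxy-6-pentylbenzoic acid
Conditions: KOH (6 equiv), DMSO/H2O 4:1, 95 °C, 8 h; then cold 1 M HCl to pH 2
Reagents that add atoms: potassium hydroxide, [K+].[OH-]
Why: Saponification of the di-ortho-substituted benzoate is made practical by poorly solvated hydroxide in aqueous DMSO, both ethers are inert to base, and cold acidification avoids decarboxylation.

Step 6
Reactants: 6 methyl 2,4-dihydroxy-6-pentylbenzoate
Product: 10 methyl 4-(benzyloxy)-2-hydroxy-6-pentylbenzoate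
Conditions: BnBr (1.05 equiv), K2CO3 (1.1 equiv), acetone, reflux, 8 h
Reagents that add atoms: benzyl bromide, BrCc1ccccc1
Why: Regioselective Williamson benzylation of the non-chelated 4-OH follows the same selectivity as step 3 and temporarily masks the future depside oxygen.

Step 7
Reactants: 10 methyl 4-(benzyloxy)-2-hydroxy-6-pentylbenzoate
Product: 11 methyl 4-(benzyloxy)-2-methoxy-6-pentylbenzoate
Conditions: MeI (3 equiv), K2CO3 (3 equiv), DMF, 40 °C, 16 h
Reagents that add atoms: iodomethane, CI
Why: Williamson methylation of the only remaining phenol, under forcing conditions, installs the 2'-O-methyl group with no regiochemical ambiguity.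

Step 8
Reactants: 11 methyl 4-(benzyloxy)-2-methoxy-6-pentylbenzoate
Product: 12 4-(benzyloxy)-2-methoxy-6-pentylbenzoic acid
Conditions: KOH (6 equiv), DMSO/H2O 4:1, 95 °C, 6 h; then cold 1 M HCl to pH 2
Reagents that add atoms: potassium hydroxide, [K+].[OH-]
Why: This is the same saponification as in step 5, on a slightly less hindered ester that carries only base-stable ethers.

Step 9
Reactants: 12 4-(benzyloxy)-2-methoxy-6-pentylbenzoic acid
Product: 13 4-hydroxy-2-methoxy-6-pentylbenzoic acid
Conditions: H2 (1 atm), Pd/C (10 wt% Pd), EtOAc, rt, 3 h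
Reagents that add atoms: none
Why: Catalytic hydrogenolysis of the benzylic C–O bond frees the 4-OH under neutral conditions without touching the acid, the methyl ether or the arene.

Step 10
Reactants: 13 4-hydroxy-2-methoxy-6-pentylbenzoic acid
Product: 14 benzyl 4-hydroxy-2-methoxy-6-pentylbenzoate
Conditions: BnBr (1.05 equiv), KHCO3 (1.2 equiv), DMF, rt to 40 °C, 12 h
Reagents that add atoms: benzyl bromide, BrCc1ccccc1
Why: In this carboxylate SN2 O-alkylation, hydrogen carbonate ionises only the carboxylic acid (pKa about 4) and not the phenol (pKa about 9), so benzyl bromide esterifies the acid selectively.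

Step 11
Reactants: 9 2-(benzyloxy)-4-methoxy-6-pentylbenzoic acid; 14 benzyl 4-hydroxy-2-methoxy-6-pentylbenzoate
Product: 16 benzyl 4-{[2-(benzyloxy)-4-methoxy-6-pentylbenzoyl]oxy}-2-methoxy-6-pentylbenzoate, via mixed anhydride 15 (not isolated)
Conditions: (CF3CO)2O (4 equiv), dry toluene, 0 °C to rt, 3 h
Reagents that add atoms: trifluoroacetic anhydride, O=C(OC(=O)C(F)(F)F)C(F)(F)F (its atoms are held only in intermediate 15)
Why: In this mixed-anhydride esterification the electron-rich, hindered aroyl trifluoroacetate is activated enough, with acylium-like character, to be captured by the unhindered 4-OH of 14, and the benzyl ether, benzyl ester and methyl ethers tolerate dilute trifluoroacetic acid at room temperature.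

Step 12
Reactants: 16 benzyl 4-{[2-(benzyloxy)-4-methoxy-6-pentylbenzoyl]oxy}-2-methoxy-6-pentylbenzoate
Product: 17 2'-O-methylperlatolic acid
Conditions: H2 (1 atm), Pd/C (10 wt% Pd), EtOAc, rt, 4 h
Reagents that add atoms: none
Why: Global catalytic hydrogenolysis cleaves both benzylic C–O bonds (ether and ester) under neutral conditions in a non-nucleophilic solvent, so the depside aryl ester is not solvolysed; no stereocentre is present.

## Compound list
1 | (E)-non-3-en-2-one | CCCCC/C=C/C(C)=O | starting material
2 | dimethyl malonate | COC(=O)CC(=O)OC | starting material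
3 | dimethyl 2-(2-oxononan-4-yl)propanedioate (racemic, not isolated) | CCCCCC(CC(C)=O)C(C(=O)OC)C(=O)OC | intermediate
4 | methyl 2-hydroxy-4-oxo-6-pentylcyclohex-2-ene-1-carboxylate (racemic trans/cis mixture) | CCCCCC1CC(=O)C=C(O)C1C(=O)OC | intermediate
5 | methyl 3-bromo-2-hydroxy-4-oxo-6-pentylcyclohex-2-ene-1-carboxylate (racemic, not isolated) | CCCCCC1CC(=O)C(Br)=C(O)C1C(=O)OC | intermediate
6 | methyl 2,4-dihydroxy-6-pentylbenzoate (methyl olivetolate) | CCCCCc1cc(O)cc(O)c1C(=O)OC | intermediate
7 | methyl 2-hydroxy-4-methoxy-6-pentylbenzoate | CCCCCc1cc(OC)cc(O)c1C(=O)OC | intermediate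
8 | methyl 2-(benzyloxy)-4-methoxy-6-pentylbenzoate | CCCCCc1cc(OC)cc(OCc2ccccc2)c1C(=O)OC | intermediate
9 | 2-(benzyloxy)-4-methoxy-6-pentylbenzoic acid | CCCCCc1cc(OC)cc(OCc2ccccc2)c1C(=O)O | intermediate
10 | methyl 4-(benzyloxy)-2-hydroxy-6-pentylbenzoate | CCCCCc1cc(OCc2ccccc2)cc(O)c1C(=O)OC | intermediate
11 | methyl 4-(benzyloxy)-2-methoxy-6-pentylbenzoate | CCCCCc1cc(OCc2ccccc2)cc(OC)c1C(=O)OC | intermediate
12 | 4-(benzyloxy)-2-methoxy-6-pentylbenzoic acid | CCCCCc1cc(OCc2ccccc2)cc(OC)c1C(=O)O | intermediate
13 | 4-hydroxy-2-methoxy-6-pentylbenzoic acid | CCCCCc1cc(O)cc(OC)c1C(=O)O | intermediate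
14 | benzyl 4-hydroxy-2-methoxy-6-pentylbenzoate | CCCCCc1cc(O)cc(OC)c1C(=O)OCc1ccccc1 | intermediate
15 | 2-(benzyloxy)-4-methoxy-6-pentylbenzoic trifluoroacetic anhydride (not isolated) | CCCCCc1cc(OC)cc(OCc2ccccc2)c1C(=O)OC(=O)C(F)(F)F | intermediate
16 | benzyl 4-{[2-(benzyloxy)-4-methoxy-6-pentylbenzoyl]oxy}-2-methoxy-6-pentylbenzoate | CCCCCc1cc(OC)cc(OCc2ccccc2)c1C(=O)Oc1cc(CCCCC)c(C(=O)OCc2ccccc2)c(OC)c1 | intermediate
17 | 2'-O-methylperlatolic acid (achiral) | CCCCCc1cc(OC)cc(O)c1C(=O)Oc1cc(CCCCC)c(C(=O)O)c(OC)c1 | target

## Counts
Total steps: 12.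
Longest linear sequence: 9 steps (1, 2, 6, 7, 8, 9, 10, 11, 12).

## Three steps most likely to fail

**Step 11 (esterification of a di-ortho-substituted acid).** The risks are slow acyl transfer, trifluoroacetylation of 14 and partial loss of benzyl groups in the acidic medium. The fallback sets out from 9. Oxalyl chloride with catalytic DMF in CH2Cl2 at 0 °C converts 9 into the isolated acyl donor 2-(benzyloxy)-4-methoxy-6-pentylbenzoyl chloride F4, freed of volatiles by evaporation. F4 is then added to 14 with Et3N and catalytic DMAP in CH2Cl2 at 0 °C to rt. This basic, acid-free acylation comes back to the route at 16.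

**Step 2 (aromatisation).** The risks are partial ring bromination, which gives mixtures, and loss of the ester group on overheating. The fallback sets out from 4 and makes over-bromination the intended outcome. Br2 (3 equiv) in AcOH at rt both aromatises and brominates, giving one crystalline compound, methyl 3,5-dibromo-2,4-dihydroxy-6-pentylbenzoate F1. Hydrodebromination of F1 with H2, Pd/C and NaOAc in MeOH at rt removes both halogens and comes back to the route at 6.

**Step 5 (the more hindered of the two saponifications).** The risks are incomplete hydrolysis and decarboxylation on prolonged heating. The fallback sets out from 8 and avoids attack of hydroxide on the shielded carbonyl. LiAlH4 in THF (0 °C to reflux) gives [2-(benzyloxy)-4-methoxy-6-pentylphenyl]methanol F2. MnO2 in CH2Cl2 oxidises F2 to 2-(benzyloxy)-4-methoxy-6-pentylbenzaldehyde F3. Pinnick oxidation of F3 (NaClO2, NaH2PO4, 2-methylbut-2-ene, t-BuOH/H2O, rt) comes back to the route at 9.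

## Further compounds
F1 | step 2 | methyl 3,5-dibromo-2,4-dihydroxy-6-pentylbenzoate | CCCCCc1c(Br)c(O)c(Br)c(O)c1C(=O)OC
F2 | step 5 | [2-(benzyloxy)-4-methoxy-6-pentylphenyl]methanol | CCCCCc1cc(OC)cc(OCc2ccccc2)c1CO
F3 | step 5 | 2-(benzyloxy)-4-methoxy-6-pentylbenzaldehyde | CCCCCc1cc(OC)cc(OCc2ccccc2)c1C=O
F4 | step 11 | 2-(benzyloxy)-4-methoxy-6-pentylbenzoyl chloride | CCCCCc1cc(OC)cc(OCc2ccccc2)c1C(=O)Cl
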